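**Assumption:** The target has no stereocentres and no E/Z-stereogenic alkene, so it is achiral and "single enantiomer" imposes no constraint. The only stereocentre in the route (carbinol 7, racemic) is erased in Step 4.

## Retrosynthetic overview

1. The pyran ring is the only ring formed, and it is formed last: formal [3+3] annulation of prenal onto the 4-OH / C5–H of benzophenone 9.
2. The aryl–C(=O) bond comes from an aryllithium (directed ortho-metalation) adding to 4-(methoxymethoxy)benzaldehyde, followed by oxidation.
3. The C-prenyl bond comes from directed ortho-metalation between the two OMOM groups of bis-MOM 5-methoxyresorcinol, then prenyl bromide.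
4. Both aromatic rings are bought; the methyl ether is present from the start, so no selective methylation is needed.

## Route

**Step 1**
Reactants: 1, 5-methoxyresorcinol; 2, chloromethyl methyl ether (MOMCl)
Product: 3, 1-methoxy-3,5-bis(methoxymethoxy)benzene
Conditions: NaH (2.4 eq), MOMCl (2.4 eq), DMF, 0 °C → rt
Reagents that add atoms: MOMCl, COCCl
Why: Williamson O-alkylation of both phenoxides; the MOM ethers survive organolithiums and act as the ortho-directing groups for Steps 2 and 3.

**Step 2**
Reactants: 3; 4, prenyl bromide (1-bromo-3-methylbut-2-ene)
Product: 5, 5-methoxy-1,3-bis(methoxymethoxy)-2-(3-methylbut-2-en-1-yl)benzene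
Conditions: n-BuLi (1.1 eq), THF, 0 °C, 1 h; CuI (1.0 eq), −40 °C; prenyl bromide, −40 °C → rt
Reagents that add atoms: prenyl bromide, CC(C)=CCBr
Why: Directed ortho-metalation should favour the CH flanked by two chelating OMOM groups (para to OMe) over the two OMOM/OMe-flanked positions, and the arylcopper gives SN2 (α) prenylation.

**Step 3**
Reactants: 5; 6, 4-(methoxymethoxy)benzaldehyde
Product: 7, (RS)-[6-methoxy-2,4-bis(methoxymethoxy)-3-(3-methylbut-2-en-1-yl)phenyl][4-(methoxymethoxy)phenyl]methanol (racemic)
Conditions: n-BuLi (1.2 eq), TMEDA, THF, 0 °C, 1 h; then 6, −78 °C → rt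
Reagents that add atoms: 4-(methoxymethoxy)benzaldehyde, COCOc1ccc(C=O)cc1
Why: Second directed ortho-metalation at one of the two equivalent remaining ring CH positions (between OMOM and OMe), then 1,2-addition to the aldehyde; the new carbinol centre is racemic and is destroyed in Step 4.

**Step 4**
Reactants: 7
Product: 8, [6-methoxy-2,4-bis(methoxymethoxy)-3-(3-methylbut-2-en-1-yl)phenyl][4-(methoxymethoxy)phenyl]methanone
Conditions: Dess–Martin periodinane, NaHCO3, CH2Cl2, 0 °C → rt
Reagents that add atoms: none
Why: Buffered Dess–Martin oxidation of the doubly benzylic alcohol to the benzophenone; the prenyl alkene and the MOM/methyl ethers are inert, and the buffer prevents ionisation of the electron-rich benzhydrol.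

**Step 5**
Reactants: 8
Product: 9, [2,4-dihydroxy-6-methoxy-3-(3-methylbut-2-en-1-yl)phenyl](4-hydroxyphenyl)methanone
Conditions: conc. HCl (few equiv), MeOH, rt → 40 °C
Reagents that add atoms: none
Why: Acetal solvolysis removes all three MOM groups while the aryl methyl ether stays; conditions are kept mild so the prenyl group does not cyclise onto a flanking OH to give a chroman.

**Step 6**
Reactants: 9; 10, prenal (3-methylbut-2-enal)
Product: 11, vismiaphenone F, [7-hydroxy-5-methoxy-2,2-dimethyl-8-(3-methylbut-2-en-1-yl)-2H-chromen-6-yl](4-hydroxyphenyl)methanone
Conditions: prenal (2 eq), ethylenediammonium diacetate (20 mol %), toluene, reflux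
Reagents that add atoms: prenal, CC(C)=CC=O
Why: Knoevenagel-type condensation at C5 (the only free CH on the electron-rich ring), then ortho-quinone methide formation and oxa-6π electrocyclisation onto the adjacent 4-OH. The 6-position is OMe, the 2-OH is not adjacent to C5, and the 4-hydroxybenzoyl ring is too electron-poor to react, so only one chromene can form.

## Compound list

1 | 5-methoxyresorcinol | COc1cc(O)cc(O)c1 | starting material
2 | chloromethyl methyl ether | COCCl | starting material (reagent)
3 | 1-methoxy-3,5-bis(methoxymethoxy)benzene | COCOc1cc(OC)cc(OCOC)c1 | intermediate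
4 | prenyl bromide | CC(C)=CCBr | starting material (reagent)
5 | 5-methoxy-1,3-bis(methoxymethoxy)-2-(3-methylbut-2-en-1-yl)benzene | COCOc1cc(OC)cc(OCOC)c1CC=C(C)C | intermediate
6 | 4-(methoxymethoxy)benzaldehyde | COCOc1ccc(C=O)cc1 | starting material
7 | (RS)-[6-methoxy-2,4-bis(methoxymethoxy)-3-prenylphenyl][4-(methoxymethoxy)phenyl]methanol (racemic) | COCOc1ccc(cc1)C(O)c1c(OC)cc(OCOC)c(CC=C(C)C)c1OCOC | intermediate
8 | [6-methoxy-2,4-bis(methoxymethoxy)-3-prenylphenyl][4-(methoxymethoxy)phenyl]methanone | COCOc1ccc(cc1)C(=O)c1c(OC)cc(OCOC)c(CC=C(C)C)c1OCOC | intermediate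
9 | (2,4-dihydroxy-6-methoxy-3-prenylphenyl)(4-hydroxyphenyl)methanone | COc1cc(O)c(CC=C(C)C)c(O)c1C(=O)c1ccc(O)cc1 | intermediate
10 | prenal (3-methylbut-2-enal) | CC(C)=CC=O | starting material (reagent)
11 | vismiaphenone F | COc1c2c(c(CC=C(C)C)c(O)c1C(=O)c1ccc(O)cc1)OC(C)(C)C=C2 | target

## Summary

Total steps: 6. Longest linear sequence: 6 (from 5-methoxyresorcinol).

Steps most likely to fail, with fallbacks:

1. **Step 2 (site selectivity of the first lithiation, and SN2 vs SN2′ prenylation).** Lithiation between OMOM and OMe could compete and give an isomeric prenyl arene that is hard to separate. Fallback: fix the regiochemistry by symmetry instead. Acylate phloroglucinol with 4-hydroxybenzoic acid, tris-MOM protect (one chelated OH remains), O-prenylate that OH (Mitsunobu), run a para-Claisen–Cope rearrangement to place the prenyl para to it, methylate the released OH, and remove the MOM groups to reach 9.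

2. **Step 3 (ring lithiation versus benzylic/allylic deprotonation of the prenyl CH2, and addition of a hindered aryllithium).** Fallback: switch to electrophilic acylation. Friedel–Crafts acylate 5-methoxyresorcinol with 4-hydroxybenzoic acid (Eaton's reagent) to build the benzophenone first, then C-prenylate at C3, the carbon between the two OH groups (prenyl bromide, aq. KOH), to reach 9. This is shorter but less selective at both steps.

3. **Step 6 (annulation on an acyl-deactivated, fully flanked phenol carrying three free OH groups).** Fallback: form the pyran before the ketone exists. Deprotect 5 to the symmetric 5-methoxy-2-prenylresorcinol and annulate with prenal (either OH gives the same chromene). Then MOM-protect the remaining OH, install the aroyl group at the single remaining ring CH by lithiation, addition to 6 and oxidation, and deprotect.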